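The earlier runs and the new flask come from a simulation with constants of no real substance; the scatter is artificial.

Two questions stand on this flask, and I answer both by following the fraction of G left, not the fraction made.

| flask | G | Q | remark | time |
|---|---|---|---|---|
| Monday's | 2 M | 26 mM | run made earlier |  |
| Friday's | 2 M | 100 mM | run made earlier |  |
| flask | 2.0 M | 52 mM |  | 4.0 min |

- Monday's (time / min: X / %, G / %): 0.167: 1.9, 98.2; 0.500: 2.7, 96.4; 0.833: 4.3, 95.1; 1.33: 5.8, 94.1; 2.00: 8.4, 91.7; 2.50: 9.8, 90.3
- Friday's (time / min: X / %, G / %): 0.200: 5.7, 94.2; 0.333: 8.2, 92.5; 0.500: 10.4, 89.8; 0.833: 14.7, 85.2; 1.33: 19.3, 80.0; 2.50: 29.8, 69.6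

(each reading ± 0.3 percentage points)

- whether the average number of monomer units in a chain (chains begun, living or dead) reaches 8.0 by 4.0 min (no / yes)
- average number of monomer units in a chain (chains begun, living or dead) at 4.0 min

- the average divides the monomer in chains by the number of chains begun, living and dead together
- on the list of suspects stand: 2 Q -> L; G + J -> X + J; X + J -> G + J; G + Q -> J + X
- the earlier runs do not show the number of chains; that part of a forecast is a guess

How fast does that fraction fall? From 0.500 min to 2.50 min I take the fall of its logarithm per minute and divide by the charge of Q as a fraction of the charge of G. I call this the loss constant, a pseudo-first-order constant per unit of charge ratio. Monday's run reads 2.51 /min and Friday's 2.55 /min, close together although Friday's Q charge is 3.85 times Monday's, at the same charge of G. So I carry the mean, 2.53 /min.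

What must be left? This flask's charge ratio is 2.60%, and I guess one chain per Q, each taking one G at the start. A length of 8.0 then needs G down to 79.2%.

Does it get there? I reckon 74.9% left at 4.0 min, lower, so yes, with a length of 9.67.

The forecast also says yes and 9.7, taking G + Q as “fast and nearly complete, giving about one chain per Q”.

The flask gives yes and 10.2.

    2 Q → L (k = 0.0515 /M/s)
    G + J → X + J, rate k2*[J]*[G] (k = 0.0469 /M/s)
    X + J → G + J, rate k3*[J] as long as [X] is above zero (k = 0.0403 /s)
    G + Q → J + X (k = 0.0872 /M/s)

Between 2.00 min and 4.00 min, G in this flask goes from 84.3% to 74.0%, so the loss constant reads 2.52 /min, and at 4.00 min X in this flask is made 1.72 times faster than it is used up, each step taken net. For the run at twice the dilution, taking the same charge ratio and assuming the pace halved, the loss constant reckons a length of 5.62, but that run ends lower, at 2.13.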